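- A small charge stands in the midnight flask, 0.0540 M of substrate against 0.250 M of partner, so I treat it as a correction to the spring run and compute only the correction.

| flask | substrate | partner | time |
|---|---|---|---|
| dawn | 0.250 M | 0.250 M |  |
| spring | 0.120 M | 0.250 M |  |
| winter | 0.250 M | 0.500 M |  |
| midnight | 0.0540 M | 0.250 M | 19 min |

| run | time / min | [target] / M |
|---|---|---|
| dawn run | 0.68 | 0.0206 |
| dawn run | 2.1 | 0.0528 |
| dawn run | 4.0 | 0.0737 |
| dawn run | 6.3 | 0.0898 |
| dawn run | 9.0 | 0.1002 |
| dawn run | 12 | 0.1081 |
| dawn run | 15 | 0.1113 |
| dawn run | 19 | 0.1144 |
| spring run | 0.68 | 0.0114 |
| spring run | 2.1 | 0.0286 |
| spring run | 4.0 | 0.0427 |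
| spring run | 6.3 | 0.0552 |
| spring run | 9.0 | 0.0626 |
| spring run | 12 | 0.0683 |
| spring run | 15 | 0.0725 |
| spring run | 19 | 0.0768 |
| winter run | 0.68 | 0.0419 |
| winter run | 2.1 | 0.0897 |
| winter run | 4.0 | 0.1232 |
| winter run | 6.3 | 0.1440 |
| winter run | 9.0 | 0.1581 |
| winter run | 12 | 0.1680 |
| winter run | 15 | 0.1703 |
| winter run | 19 | 0.1754 |

(readings scatter by 0.001 M)

- Overall: substrate + partner -> target.
- Constant volume, constant temperature.
- A reading of a species includes what of it is bound.
- An order is taken over about fifteen percent of the charge, up and down.

* how the opening rate goes with [partner] round the charge of the dawn run: the exponent of the rate at two percent of substrate gone to target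
* how the opening rate goes with [substrate] round the charge of the dawn run: the exponent of the rate at two percent of substrate gone to target (one fixed amount of target, the same in the runs compared)
* target in the midnight run at 19 min, as a share of the substrate charged

- My first estimate: partner stands at 4.63 times the substrate at midnight, so a pseudo-first-order picture keeps the share of substrate turned to target independent of charge, and midnight repeats the spring reading of 64.0 % at 19 min.
- The objection is computed from the runs: with the same partner, the dawn run reads 45.8 %, and its share is lower than the spring share. The share therefore moves with charge.
- My better estimate uses the share slope g, the rise in the 19 min share per molar taken off the substrate charge at 0.250 M of partner: g = 1.40 /M. Adding g times the step from spring to midnight to the spring share gives 73.3 %.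
- The next objection is the extension. The step beyond spring is about half of the span between the two runs. Scatter moves the estimate by 1.3 percentage points, but a straight line through two charges remains an assumption, so my margin is wider than that.
- For the orders I compare the first readings. Winter over dawn gives 1.02 for partner, and spring over dawn gives 0.806 for substrate. The objection to the second is its scatter of 0.137: two such margins reach past 1, so I can't separate that reading from first order.
- The forecast gives 1.03 (0.9 to 1.17), 0.85 (0.68 to 1), “suggesting mild saturation”, and 79 % (71 % to 86 %). Its share stands above mine by 5.7 points.

- The flask gives 1.0 for partner, 1.0 for substrate and 76.1 % at midnight. The steps behind the readings are these: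

    substrate + partner ⇌ target + by-product (0.6060 /M/min, 0.3162 /M/min)
    2 partner → lost reagent (0.1404 /M/min)
    partner + by-product ⇌ reagent-by-product salt, settled at all times (86.50 /M)

- The spring rate over the dawn rate, with the same amount of target made, is 0.46, for a charge ratio of 0.480. Over the step from spring to midnight, g is worth 9.3 points, while the flask rises 12 points from the spring reading. The slope over that step is therefore 1.83 /M, steeper than g.

(Readings and results stem from a simulated flask for an exercise; noise was put on by code.)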